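## Retrosynthetic overview
1. 8 ⇒ 6: both C2–Br bonds come from lactam C=O groups (double deoxybromination with aromatisation), so the biindole is planned as its 3,3'-bioxindole.
2. 6 ⇒ 2 + 4: the central C3–C3' bond is cut into a C3-nucleophilic oxindole dianion and a C3-electrophilic 2H-indol-2-one (an enolonium equivalent). The cut is made at the lactam level because C3-halogenated indoles react with nucleophiles at C2, not C3.
3. 2 and 4 both ⇒ 1, so the coupling is run as a half-oxidation of one commercial lactam.
4. Ring order: no ring is built. Both five-membered rings are bought in 1 and are aromatised to indoles together in the last step.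

Assumption: the SMILES has no stereocentre and no axial descriptor, so the compound is made as drawn with the 3,3' axis undefined. No enantiomer has to be selected.

## Route

Step 1
Reactants: 1 6-bromoindolin-2-one (two molecules per product)
Product: 6 6,6'-dibromo-[3,3'-biindoline]-2,2'-dione (meso/racemic mixture), via dilithio dianion 2 (not isolated), via N-lithio 3-iodolactam 3 (not isolated), via 6-bromo-2H-indol-2-one 4 (not isolated), via dilithium salt 5 (not isolated)
Conditions: LiN(iPr)2 (commercial solution, 2.1 equiv), THF, −78 to −40 °C, Ar; I2 (0.50 equiv per 1) in THF added over 1 h at −78 °C, then to 0 °C; degassed AcOH (1.5 equiv); crude solid triturated under Ar and used directly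
Reagents that add atoms: none
Why: Proposed new method: slow addition of limiting I2 iodinates half of the C3-nucleophilic dianion 2 to the N-lithio 3-iodolactam 3, which loses lithium iodide to give the aza-ortho-xylylene 4, an enolonium equivalent that is electrophilic only at C3, and the remaining dianion 2 (C3-selective, as in dianion alkylations of oxindoles, and far more reactive than the product salt 5, which is what should hold the oxidation at the dihydro level) adds to it in an oxidative enolate homocoupling whose closest known relatives are the I2-mediated dimerisation of 3-substituted oxindole enolates and the nucleophile capture of indol-2-ones released from 3-halooxindoles; the two new C3 stereocentres arise unselectively (meso plus racemate), which does not matter because step 2 removes both.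

Step 2
Reactants: 6 6,6'-dibromo-[3,3'-biindoline]-2,2'-dione
Product: 8 2,2',6,6'-tetrabromo-1H,1'H-3,3'-biindole (target), via bis(dibromophosphate) 7 (not isolated)
Conditions: POBr3 (5 equiv), imidazole (2.4 equiv), ClCH2CH2Cl, reflux, Ar, 16–24 h; ice-water quench; SiO2
Reagents that add atoms: phosphorus oxybromide (POBr3), O=P(Br)(Br)Br
Why: This is the standard dehydrative bromination of an oxindole to a 2-bromoindole (Vilsmeier-type imidoyl halide formation) run twice: each lactam oxygen is phosphorylated, bromide displaces dibromophosphate at C2 and loss of the C3 proton aromatises the ring, so both C3 stereocentres vanish, the meso and racemic forms converge on one product, and the aryl bromides and N–H groups are untouched.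

## Compound list
1 | 6-bromoindolin-2-one (6-bromooxindole) | O=C1Cc2ccc(Br)cc2N1 | starting material
2 | 6-bromo-1-lithio-2-(lithiooxy)-1H-indole (N,C3-dianion of 1, drawn as the N,O-dilithio form) | [Li]Oc1cc2ccc(Br)cc2n1[Li] | intermediate
3 | 6-bromo-3-iodo-1-lithioindolin-2-one (racemic) | [Li]N1C(=O)C(I)c2ccc(Br)cc21 | intermediate
4 | 6-bromo-2H-indol-2-one (aza-ortho-xylylene) | O=C1C=C2C=CC(Br)=CC2=N1 | intermediate
5 | N,N'-dilithio salt of 6 (meso/racemic mixture) | O=C1N([Li])c2cc(Br)ccc2C1C1C(=O)N([Li])c2cc(Br)ccc12 | intermediate
6 | 6,6'-dibromo-[3,3'-biindoline]-2,2'-dione (C3/C3' unselective, meso plus racemate) | O=C1Nc2cc(Br)ccc2C1C1C(=O)Nc2cc(Br)ccc12 | intermediate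
7 | 6,6'-dibromo-1H,1'H-[3,3'-biindole]-2,2'-diyl bis(phosphorodibromidate) | O=P(Br)(Br)Oc1[nH]c2cc(Br)ccc2c1-c1c(OP(=O)(Br)Br)[nH]c2cc(Br)ccc12 | intermediate
8 | 2,2',6,6'-tetrabromo-1H,1'H-3,3'-biindole | Brc1ccc2c(-c3c(Br)[nH]c4cc(Br)ccc34)c(Br)[nH]c2c1 | target

## Totals and risks
Total step count: 2. Longest linear sequence: 2.

The route has only two steps, so both are ranked and there is no third.

**1. Step 1 (highest risk).**
- The salt 5 is itself easy to oxidise, so a second iodination and elimination can carry material on to the isoindigo and leave 1 unreacted.
- Attack of 5 on 4 (trimer) and N–C coupling are the minor risks.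
- Fallback: set out from 1 and put the two polarities into a base-free, oxidant-free coupling. Regitz diazo transfer (4-acetamidobenzenesulfonyl azide, DBU, MeCN, 0 °C to rt) gives 6-bromo-3-diazoindolin-2-one F1. Rh2(OAc)4 (1 mol %) in refluxing CH2Cl2 converts one molecule of F1 into an electrophilic rhodium carbenoid. The nucleophilic diazo carbon of a second molecule attacks it, and loss of nitrogen gives the insoluble (E)-6,6'-dibromoisoindigo F2, which is collected by filtration. Zn dust in hot AcOH then saturates the central alkene without touching the aryl bromides, and the sequence comes back to the route at 6.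

**2. Step 2.**
- The second lactam may react sluggishly.
- The neighbouring lactam oxygen may close onto the activated C2 to give a 2,2'-oxygen-bridged furan.
- Traces of Br2 or air may oxidise 6 to the isoindigo.
- Fallback: set out from 6 and separate deoxygenation from halogenation. iBu2AlH (6 equiv, CH2Cl2/toluene, 0 °C to rt, aqueous work-up) reduces each lactam to the hemiaminal, which eliminates to the indole and gives 6,6'-dibromo-1H,1'H-3,3'-biindole F3. NBS (2.0 equiv, THF, −78 to 0 °C) then brominates the only free pyrrole position of each 3-substituted indole, and the sequence comes back to the route at 8.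

## Further compounds
F1 | step 1 | 6-bromo-3-diazoindolin-2-one | [N-]=[N+]=C1C(=O)Nc2cc(Br)ccc12
F2 | step 1 | (E)-6,6'-dibromo-[3,3'-biindolinylidene]-2,2'-dione (6,6'-dibromoisoindigo) | O=C1Nc2cc(Br)ccc2/C1=C1\C(=O)Nc2cc(Br)ccc12
F3 | step 2 | 6,6'-dibromo-1H,1'H-3,3'-biindole | Brc1ccc2c(c1)[nH]cc2-c1c[nH]c2cc(Br)ccc12
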